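**Retrosynthetic overview**
1. Target ⇐ diol 24: 6‑OH‑directed epoxidation of C8=C9, acylation of 6‑OH, enzymatic unmasking of the phenol.
2. C4/C5/C6 of diol 24 ⇐ bicyclic dienone 14: CBS reduction, OH‑directed epoxidation, 1,2‑hydride‑shift rearrangement (sets the trans ring fusion), isopropyl‑cerium addition, OH‑directed reduction at C6.
3. Seven‑membered ring ⇐ ring‑closing metathesis (C8=C9) after aldol attachment of the C6–C8 unit at C5; dehydration gives 14.
4. Quaternary C1 ⇐ ketoreductase reduction of achiral 3‑allylcyclopentenone (first stereocentre), OH‑directed Simmons–Smith, Li/NH3 cyclopropane cleavage to a regiodefined enolate.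
5. Ring order: cyclopentane (from the starting material), then cycloheptene (RCM), then oxirane (last).

Assumption: daucane numbering is used (C1 = methyl‑bearing ring‑fusion carbon, C4 = isopropyl carbinol, C5 = ring‑fusion CH, C6 = ester carbon, C8/C9 = epoxide carbons); β = face of the C1 methyl; all numbered starting materials are taken as commercial.

---

**Step 1**
Reactants: 1 (3‑ethoxycyclopent‑2‑en‑1‑one), 2 (allylmagnesium bromide)
Product: 3 (3‑allylcyclopent‑2‑en‑1‑one)
Conditions: allylMgBr, THF, −78 → 0 °C; then 1 M HCl, 0 °C, 15 min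
Reagents that add atoms: allylmagnesium bromide, C=CC[Mg]Br
Why: Stork–Danheiser sequence (1,2‑addition to the vinylogous ester, then acid hydrolysis/transposition); brief cold acid avoids conjugating the skipped diene.

**Step 2**
Reactants: 3
Product: 4 ((S)‑3‑allylcyclopent‑2‑en‑1‑ol)
Conditions: (S)‑selective ketoreductase (NADPH‑dependent alcohol dehydrogenase), NADP+ (cat.), i‑PrOH (10 vol %), phosphate buffer pH 7, 30 °C
Reagents that add atoms: none
Why: Ketoreductase‑catalysed asymmetric carbonyl reduction; the enzyme differentiates the CH2 and vinyl flanks of the prochiral ketone, reduces only C=O, and sets the first stereocentre (S).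

**Step 3**
Reactants: 4, 5 (diiodomethane)
Product: 6 ((1R,2S,5R)‑5‑allylbicyclo[3.1.0]hexan‑2‑ol; OH syn to the cyclopropane CH2)
Conditions: Et2Zn, CH2I2, CH2Cl2, −10 → 0 °C
Reagents that add atoms: diiodomethane, ICI
Why: Hydroxyl‑directed Simmons–Smith (Furukawa) cyclopropanation; the zinc alkoxide delivers CH2 syn to OH onto the allylic alkene only, relaying the carbinol configuration to the future C1.

**Step 4**
Reactants: 6
Product: 7 ((1R,5R)‑5‑allylbicyclo[3.1.0]hexan‑2‑one)
Conditions: Dess–Martin periodinane, NaHCO3, CH2Cl2, rt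
Reagents that add atoms: none
Why: Dess–Martin oxidation of the secondary alcohol; cyclopropane and terminal alkene are inert.

**Step 5**
Reactants: 7, 8 (chlorotrimethylsilane)
Product: 9 ((R)‑[(3‑allyl‑3‑methylcyclopent‑1‑en‑1‑yl)oxy]trimethylsilane)
Conditions: Li, NH3(l)/THF, −78 °C; evaporate NH3; then TMSCl, Et3N, THF, −78 → 0 °C
Reagents that add atoms: chlorotrimethylsilane, C[Si](C)(C)Cl
Why: Dissolving‑metal reductive cleavage of the cyclopropyl ketone breaks the exocyclic C–CH2 bond α to the carbonyl. The CH2 becomes the C1 methyl (quaternary centre, R), and the enolate forms only toward C5 and is trapped as the silyl enol ether.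

**Step 6**
Reactants: 10 (3‑methylbut‑3‑en‑1‑ol)
Product: 11 (3‑methylbut‑3‑enal)
Conditions: Dess–Martin periodinane, NaHCO3, CH2Cl2, 0 °C; used at once as a cold solution
Reagents that add atoms: none
Why: Buffered Dess–Martin oxidation gives the β,γ‑unsaturated aldehyde without isomerisation to the enal.

**Step 7**
Reactants: 9, 11
Product: 12 ((3R)‑3‑allyl‑2‑(1‑hydroxy‑3‑methylbut‑3‑en‑1‑yl)‑3‑methylcyclopentan‑1‑one; mixture at C5/C6)
Conditions: MeLi, THF, 0 °C; then −78 °C, add 11; AcOH quench at −78 °C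
Reagents that add atoms: none beyond the two reactants
Why: MeLi releases the regiodefined lithium enolate, which undergoes aldol addition at C5; the new C5/C6 centres are erased in step 9, so their ratio does not matter.

**Step 8**
Reactants: 12
Product: 13 (bicyclic β‑hydroxy ketone: 4‑oxo‑6‑hydroxy‑Δ8(9) hydroazulene, C1 R; mixture at C5/C6)
Conditions: Hoveyda–Grubbs II (5 mol %), toluene (5 mM), 60 °C
Reagents that add atoms: none (ethylene lost)
Why: Ring‑closing metathesis of the allyl and 2‑methylallyl groups forms the seven‑membered ring with the trisubstituted C8=C9 alkene.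

**Step 9**
Reactants: 13
Product: 14 ((3aR)‑3a,6‑dimethyl‑3,3a,4,7‑tetrahydroazulen‑1(2H)‑one; 4‑oxo‑Δ5(6),Δ8(9))
Conditions: MsCl, Et3N, CH2Cl2, 0 °C → rt
Reagents that add atoms: none
Why: Mesylation and in‑situ E1cB elimination; all diastereomers converge on one ring‑constrained enone, and the amine base is too weak to conjugate the skipped diene.

**Step 10**
Reactants: 14
Product: 15 ((1S,3aR)‑3a,6‑dimethyl‑1,2,3,3a,4,7‑hexahydroazulen‑1‑ol; 4β‑OH, cis to the C1 methyl)
Conditions: (R)‑Me‑CBS (20 mol %), catecholborane, toluene, −78 °C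
Reagents that add atoms: none
Why: Corey–Bakshi–Shibata reduction; catalyst‑controlled 1,2‑hydride delivery (alkylidene side as the large group) gives the 4S alcohol and leaves both alkenes untouched.

**Step 11**
Reactants: 15, 16 (tert‑butyl hydroperoxide)
Product: 17 (5β,6β‑epoxy‑4β‑ol; daucane 1R,4S,5R,6R)
Conditions: VO(acac)2 (5 mol %), t‑BuOOH (decane), CH2Cl2, 0 °C → rt
Reagents that add atoms: tert‑butyl hydroperoxide, CC(C)(C)OO
Why: Vanadium‑catalysed hydroxyl‑directed epoxidation; oxygen is delivered syn to the allylic OH onto C5=C6 only, and C8=C9 has no directing group.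

**Step 12**
Reactants: 17, 18 (tert‑butyldimethylsilyl triflate)
Product: 19 ((3aR,8R,8aS)‑8‑(tert‑butyldimethylsilyloxy)‑3a,6‑dimethyl‑3,3a,4,7,8,8a‑hexahydroazulen‑1(2H)‑one; 4‑oxo, 5α‑H, 6β‑OTBS)
Conditions: TBSOTf, i‑Pr2NEt, 4 Å MS, CH2Cl2, −45 °C
Reagents that add atoms: TBSOTf, CC(C)(C)[Si](C)(C)OS(=O)(=O)C(F)(F)F
Why: Jung "non‑aldol aldol" (semipinacol 1,2‑hydride shift); the silyl‑activated epoxide opens at tertiary C5 while the antiperiplanar C4–H migrates with inversion. This gives the C4 ketone and 5α‑H (trans ring fusion, 5S), with the epoxide oxygen retained on C6 as the silyl ether.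

**Step 13**
Reactants: 19, 20 (isopropyllithium)
Product: 21 ((3R,3aS,4R,8aR)‑4‑(tert‑butyldimethylsilyloxy)‑3‑isopropyl‑6,8a‑dimethyl‑1,2,3,3a,4,5,8,8a‑octahydroazulen‑3‑ol)
Conditions: i‑PrLi, anhydrous CeCl3, THF, −78 °C
Reagents that add atoms: isopropyllithium, [Li]C(C)C
Why: Organocerium (Imamoto) 1,2‑addition without enolisation or β‑elimination; attack on the α face, opposite the axial C1 methyl and the 6β‑OTBS, gives the 4β‑OH tertiary carbinol (4R).

**Step 14**
Reactants: 21
Product: 22 (diol; 4β‑OH, 6β‑OH)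
Conditions: TBAF, THF, rt → 40 °C
Reagents that add atoms: none
Why: Fluoride desilylation; no carbonyl is present, so no retro‑aldol is possible.

**Step 15**
Reactants: 22
Product: 23 ((3R,3aR,8aR)‑3‑hydroxy‑3‑isopropyl‑6,8a‑dimethyl‑2,3,3a,5,8,8a‑hexahydroazulen‑4(1H)‑one)
Conditions: Dess–Martin periodinane, NaHCO3, CH2Cl2, 0 °C
Reagents that add atoms: none
Why: Dess–Martin oxidation of the only secondary alcohol; neutral conditions preserve the tertiary β‑hydroxy ketone and the C5 configuration.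

**Step 16**
Reactants: 23
Product: 24 ((3R,3aS,4S,8aR)‑3‑isopropyl‑6,8a‑dimethyl‑1,2,3,3a,4,5,8,8a‑octahydroazulene‑3,4‑diol)
Conditions: Me4NBH(OAc)3, MeCN/AcOH (1:1), −30 °C
Reagents that add atoms: none
Why: Evans–Saksena hydroxyl‑directed reduction; the borohydride bound to the 4β‑oxygen delivers hydride intramolecularly to the β face of C6, giving the 1,3‑anti diol with 6α‑OH (6S).

**Step 17**
Reactants: 24, 16 (tert‑butyl hydroperoxide)
Product: 25 (8α,9α‑epoxy diol; 8R,9S)
Conditions: VO(acac)2 (5 mol %), t‑BuOOH, CH2Cl2, 0 °C → rt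
Reagents that add atoms: tert‑butyl hydroperoxide, CC(C)(C)OO
Why: Vanadium‑catalysed epoxidation directed by the homoallylic 6α‑OH; oxygen adds to C8=C9 syn to that hydroxyl, and the tertiary 4‑OH is too remote to compete.

**Step 18**
Reactants: 25, 26 (4‑acetoxybenzoyl chloride)
Product: 27 (8α,9α‑epoxy diol 6‑O‑(4‑acetoxybenzoate))
Conditions: DMAP, Et3N, CH2Cl2, 0 °C → rt
Reagents that add atoms: 4‑acetoxybenzoyl chloride, CC(=O)Oc1ccc(cc1)C(Cl)=O
Why: DMAP‑catalysed acylation of the only secondary alcohol; the tertiary OH is unreactive and the basic medium protects the epoxide.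

**Step 19**
Reactants: 27
Product: 28 (target)
Conditions: lipase (immobilised Candida antarctica lipase B), n‑BuOH, MTBE, 40 °C
Reagents that add atoms: none
Why: Lipase‑catalysed alcoholysis cleaves the unhindered phenolic acetate under neutral conditions, leaving the hindered secondary benzoate, the epoxide and the tertiary alcohol intact.

---

**Compound list**
1 | 3‑ethoxycyclopent‑2‑en‑1‑one | CCOC1=CC(=O)CC1 | starting material
2 | allylmagnesium bromide | C=CC[Mg]Br | starting material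
3 | 3‑allylcyclopent‑2‑en‑1‑one | C=CCC1=CC(=O)CC1 | intermediate
4 | (S)‑3‑allylcyclopent‑2‑en‑1‑ol | O[C@@H]1C=C(CC=C)CC1 | intermediate
5 | diiodomethane | ICI | starting material
6 | (1R,2S,5R)‑5‑allylbicyclo[3.1.0]hexan‑2‑ol | O[C@H]1CC[C@@]2(CC=C)C[C@@H]12 | intermediate
7 | (1R,5R)‑5‑allylbicyclo[3.1.0]hexan‑2‑one | O=C1CC[C@@]2(CC=C)C[C@@H]12 | intermediate
8 | chlorotrimethylsilane | C[Si](C)(C)Cl | starting material
9 | (R)‑[(3‑allyl‑3‑methylcyclopent‑1‑en‑1‑yl)oxy]trimethylsilane | C[Si](C)(C)OC1=C[C@@](C)(CC=C)CC1 | intermediate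
10 | 3‑methylbut‑3‑en‑1‑ol | CC(=C)CCO | starting material
11 | 3‑methylbut‑3‑enal | CC(=C)CC=O | intermediate
12 | (3R)‑3‑allyl‑2‑(1‑hydroxy‑3‑methylbut‑3‑en‑1‑yl)‑3‑methylcyclopentan‑1‑one (C5/C6 mixture) | O=C1CC[C@](C)(CC=C)C1C(O)CC(C)=C | intermediate
13 | (3aR)‑8‑hydroxy‑3a,6‑dimethyl‑3,3a,4,7,8,8a‑hexahydroazulen‑1(2H)‑one (C5/C6 mixture) | O=C1CC[C@]2(C)CC=C(C)CC(O)C12 | intermediate
14 | (3aR)‑3a,6‑dimethyl‑3,3a,4,7‑tetrahydroazulen‑1(2H)‑one | O=C1CC[C@]2(C)CC=C(C)CC=C12 | intermediate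
15 | (1S,3aR)‑3a,6‑dimethyl‑1,2,3,3a,4,7‑hexahydroazulen‑1‑ol | O[C@H]1CC[C@]2(C)CC=C(C)CC=C12 | intermediate
16 | tert‑butyl hydroperoxide | CC(C)(C)OO | starting material
17 | 5β,6β‑epoxide of 15 (daucane 1R,4S,5R,6R) | O[C@H]1CC[C@]2(C)CC=C(C)C[C@H]3O[C@@]123 | intermediate
18 | tert‑butyldimethylsilyl triflate | CC(C)(C)[Si](C)(C)OS(=O)(=O)C(F)(F)F | starting material
19 | (3aR,8R,8aS)‑8‑(TBS‑oxy)‑3a,6‑dimethyl‑3,3a,4,7,8,8a‑hexahydroazulen‑1(2H)‑one | O=C1CC[C@]2(C)CC=C(C)C[C@@H](O[Si](C)(C)C(C)(C)C)[C@H]21 | intermediate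
20 | isopropyllithium | [Li]C(C)C | starting material
21 | (3R,3aS,4R,8aR)‑4‑(TBS‑oxy)‑3‑isopropyl‑6,8a‑dimethyl‑1,2,3,3a,4,5,8,8a‑octahydroazulen‑3‑ol | CC(C)[C@]1(O)CC[C@]2(C)CC=C(C)C[C@@H](O[Si](C)(C)C(C)(C)C)[C@H]21 | intermediate
22 | 6‑epimer of diol 24 (3R,3aS,4R,8aR) | CC(C)[C@]1(O)CC[C@]2(C)CC=C(C)C[C@@H](O)[C@H]21 | intermediate
23 | (3R,3aR,8aR)‑3‑hydroxy‑3‑isopropyl‑6,8a‑dimethyl‑2,3,3a,5,8,8a‑hexahydroazulen‑4(1H)‑one | CC(C)[C@]1(O)CC[C@]2(C)CC=C(C)CC(=O)[C@H]21 | intermediate
24 | (3R,3aS,4S,8aR)‑3‑isopropyl‑6,8a‑dimethyl‑1,2,3,3a,4,5,8,8a‑octahydroazulene‑3,4‑diol | CC(C)[C@]1(O)CC[C@]2(C)CC=C(C)C[C@H](O)[C@H]21 | intermediate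
25 | 8α,9α‑epoxy diol | CC(C)[C@]1(O)CC[C@]2(C)C[C@@H]3O[C@]3(C)C[C@H](O)[C@H]21 | intermediate
26 | 4‑acetoxybenzoyl chloride | CC(=O)Oc1ccc(cc1)C(Cl)=O | starting material
27 | 8α,9α‑epoxy diol 6‑O‑(4‑acetoxybenzoate) | CC(C)[C@]1(O)CC[C@]2(C)C[C@@H]3O[C@]3(C)C[C@H](OC(=O)c3ccc(OC(C)=O)cc3)[C@H]21 | intermediate
28 | target | CC(C)[C@]1(O)CC[C@]2(C)C[C@@H]3O[C@]3(C)C[C@H](OC(=O)c3ccc(O)cc3)[C@H]21 | target

---

**Total step count:** 19
**Longest linear sequence:** 18 (steps 1–5 and 7–19; step 6 is a one‑step branch)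

**Steps most likely to fail, with fallbacks**
1. **Step 12 (hydride‑shift rearrangement).** Elimination or transannular capture of the C5 cation by C8=C9 may compete. Fallback: drop the rearrangement and use hydroboration instead. Mask C8=C9 of 15 as the diol acetonide (OsO4/NMO, then 2,2‑dimethoxypropane), protect the 4‑OH as TBS, and hydroborate/oxidise C5=C6 anti to the allylic silyl ether to give 5α‑H/6α‑OH directly. Later regenerate C8=C9 by Corey–Winter olefination.
2. **Step 7 (aldol with the enolisable β,γ‑unsaturated aldehyde).** Proton transfer or isomerisation of 11 may lower the yield. Fallback: add silyl enol ether 9 to the dimethyl acetal of 11 (4,4‑dimethoxy‑2‑methylbut‑1‑ene) under TMSOTf catalysis (Mukaiyama–Noyori acetal addition). Carry the β‑methoxy ketone through RCM and eliminate MeOH with base to reach 14.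
3. **Step 16 (directed reduction next to a tertiary directing OH and a hindered ketone).** Ligand exchange on boron may be slow, or undirected attack may return the 6β‑alcohol. Fallback: bypass ketone 23 and invert C6 of 22 by SN2: Mitsunobu reaction (p‑nitrobenzoic acid, DIAD, PPh3) followed by K2CO3/MeOH gives 24.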